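If each reagent taken from the second phase removes one substrate and nothing else takes reagent, then reagent stock plus substrate reacted stays constant; I kept my books on that sum, in fractions of the substrate charged.

common to all: substrate 17 mM

| run | reagent in the second phase | remark | time | volume of the second phase over the first |
|---|---|---|---|---|
| Sunday's | 36 mM | run made earlier |  |  |
| flask | 17.9 mM |  | 8.0 h | 0.50 |

Sunday's run (percent of the substrate charged)

| time / h | target / % | substrate / % |
|---|---|---|
| 0.167 | 12 | 86 |
| 0.500 | 24 | 61 |
| 0.833 | 32 | 43 |
| 1.33 | 33 | 14 |
| 2.00 | 24 | 0 |
| 2.50 | 20 | 1 |

(scatter of a reading: 1.5 percentage points)

- amounts and yields of target count product in the second phase too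
- in the second phase: reagent in the second phase, product in the second phase; everything else is in the first
- charges count per volume of the first phase; a concentration in a rate is the amount of a species over the volume of its own phase; every rate counts per litre of the first phase
- what was read earlier has a scatter of 1.5 percentage points, one standard deviation
- the earlier runs hold the two phases in the same ratio of volumes as the flask asked about

* how much target and product in the second phase together there is at 8.0 h, in percent of the substrate charged
* part of the substrate charged that has reacted at 8.0 h

1. Opening balance. The flask holds 1.05 reagent per substrate and Sunday's run held 2.12, so substrate is the limiting reagent in the flask, by a thin margin.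

2. Target's entry. Sunday's target fell from 24% to 20% with substrate read at 0% and 1%. Reagent was never read, so booking that fall as free of reagent was my assumption.

3. Rate of spending. Sunday's substrate fell from 86% to 14% in 1.16 h, against a mean stock of 1.62. The share of the stock spent per hour, my feed constant, reads 0.383 h⁻¹.

4. Closing. With stock decaying at that constant, by 8.0 h the flask's feed offers 1.00 per substrate. I therefore committed to 100% reacted, and to target below Sunday's last 20%.

The forecast differed, with 30% of target and 67% reacted, “so reagent becomes limiting”.

The flask gave 13.6% and 98.3%.

    reagent in the reaction phase ⇌ reagent in the second phase, rate k1*([reagent in the reaction phase] - [reagent in the second phase]/K1) per volume of the first phase (partition coefficient = 2.00, kL = 1.20 × 10⁻⁴ s⁻¹)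
    substrate + reagent in the reaction phase → target (k = 0.540 M⁻¹ s⁻¹)
    target ⇌ product in the second phase, rate k3*([target] - [product in the second phase]/K3) per volume of the first phase (partition coefficient = 30.0, kL = 7.30 × 10⁻⁵ s⁻¹)
    target → decomposed product (k = 4.30 × 10⁻⁴ s⁻¹)
    target ⇌ isomer of the product (K = 1.40, k = 5.30 × 10⁻⁵ s⁻¹)

In the flask, substrate and reagent in the reaction phase made target, half of this turnover done by 1.54 h and 98.3% of the charge by 8.0 h. Target turned into decomposed product behind it, half of that turnover done by 2.18 h and 79.8% of the charge by 8.0 h. The flask's books at 8.0 h, substrate reacted plus reagent in both phases, sum to 1.05 against 1.05. At 4.00 h in the flask the feed constant gives 21.6% of the stock left, and reagent in the second phase stood at 18.9% of its charge. For the neighbour flask read at 3.0 h, it gives 71.7% reacted, and that flask shows 74.1%.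

The numbers in the tables come from a simulation for an exercise.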